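**Retrosynthetic overview**
- The strategy rests on the side-chain unit C8H=C9H–C10H2–C11H(OH): a secondary carbinol homoallylic to a Z alkene. This is the retron of heptanal plus an α-substituted allylboronate whose C8–B stereocentre is spent as the alkene forms (C10–C11 disconnection).
- The (R)-C8 allylboronate is cut at C8–C9 into vinylboronic acid pinacol ester and an 8-aryloctyl N,N-diisopropylcarbamate, joined by sparteine-mediated lithiation–borylation.
- The aryloctyl chain is cut at C1–C2 by Wittig olefination of bis-silylated 3,5-dihydroxybenzaldehyde with a 7-hydroxyheptyl ylide, followed by saturation.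
- No ring is formed: the resorcinol ring is bought intact. Bonds are made in the order C1–C2, C8–C9, C10–C11, and the two silyl ethers are removed last.

Key step: step 7

Assumption: side-chain locants run from C1 (benzylic) to C17 (methyl); (−)-sparteine is the antipode used, and its enantiomer or a surrogate would give the mirror-image series.

Step 1
Reactants: 1 3,5-dihydroxybenzaldehyde
Product: 2 3,5-bis(triisopropylsilyloxy)benzaldehyde
Conditions: TIPSCl (2.4 equiv), imidazole (5 equiv), DMF, rt
Reagents that add atoms: triisopropylsilyl chloride, CC(C)[Si](Cl)(C(C)C)C(C)C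
Why: Imidazole-promoted O-silylation of both phenols leaves the aldehyde untouched, and the bulky silyl ethers are poor directors of arene lithiation and should last through base, hydrogenation and organolithium steps until fluoride is applied.

Step 2
Reactants: 3 7-bromoheptan-1-ol
Product: 4 (7-hydroxyheptyl)triphenylphosphonium bromide
Conditions: PPh3, MeCN, reflux
Reagents that add atoms: triphenylphosphine, c1ccc(cc1)P(c1ccccc1)c1ccccc1
Why: SN2 quaternisation of triphenylphosphine by the primary bromide gives the salt, the free hydroxyl being inert under these neutral conditions.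

Step 3
Reactants: 2 3,5-bis(triisopropylsilyloxy)benzaldehyde; 4 (7-hydroxyheptyl)triphenylphosphonium bromide
Product: 6 8-[3,5-bis(triisopropylsilyloxy)phenyl]oct-7-en-1-ol (Z drawn; either geometry serves), via lithium alkoxide ylide 5 (not isolated)
Conditions: LiN(SiMe3)2 (2.1 equiv), THF, 0 °C; then 2, −78 °C to rt; H2O quench
Reagents that add atoms: none
Why: Wittig olefination in which two equivalents of amide base deprotonate both the hydroxyl and the α-carbon, the resulting non-stabilised ylide forming the C1=C2 bond with the aryl aldehyde, and the alkene geometry does not matter because the bond is saturated in the next step.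

Step 4
Reactants: 6 8-[3,5-bis(triisopropylsilyloxy)phenyl]oct-7-en-1-ol
Product: 7 8-[3,5-bis(triisopropylsilyloxy)phenyl]octan-1-ol
Conditions: H2 (1 atm), 10% Pd/C (palladium metal on carbon), EtOAc, rt
Reagents that add atoms: none
Why: Heterogeneous catalytic hydrogenation saturates the styrenyl double bond, while the aryl silyl ethers, the arene and the primary alcohol are stable in a non-protic solvent.

Step 5
Reactants: 7 8-[3,5-bis(triisopropylsilyloxy)phenyl]octan-1-ol
Product: 8 8-[3,5-bis(triisopropylsilyloxy)phenyl]octyl N,N-diisopropylcarbamate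
Conditions: iPr2NCOCl, Et3N, CH2Cl2, reflux
Reagents that add atoms: N,N-diisopropylcarbamoyl chloride, CC(C)N(C(C)C)C(Cl)=O
Why: O-Carbamoylation of the primary alcohol installs the hindered carbamate that directs and stabilises α-lithiation and later acts as the leaving group in the 1,2-shift.

Step 6
Reactants: 8 8-[3,5-bis(triisopropylsilyloxy)phenyl]octyl N,N-diisopropylcarbamate; 9 vinylboronic acid pinacol ester
Product: 12 (R)-2-{10-[3,5-bis(triisopropylsilyloxy)phenyl]dec-1-en-3-yl}-4,4,5,5-tetramethyl-1,3,2-dioxaborolane, via lithiated carbamate 10 (not isolated), via boronate complex 11 (not isolated)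
Conditions: sBuLi, (−)-sparteine, Et2O, −78 °C, 5 h; 9, −78 °C, 1 h; MgBr2·OEt2, −78 °C to reflux, 16 h; aq NH4Cl, short SiO2 plug
Reagents that add atoms: none
Why: Sparteine-mediated carbamate lithiation–borylation, in which the chiral base removes the pro-S proton next to oxygen to give the configurationally stable (S)-lithio carbamate, this adds to the vinylboronate with retention, and the vinyl group then migrates from boron to carbon anti to the departing carbamate (inversion), forming the C8–C9 bond and the (R)-C8–B centre; the bulky silyl ethers should not direct arene metalation at −78 °C, the aqueous work-up removes the magnesium Lewis acid, and sense and ee can be checked by oxidising an aliquot to the (R)-allylic alcohol.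

Step 7
Reactants: 12 (R)-2-{10-[3,5-bis(triisopropylsilyloxy)phenyl]dec-1-en-3-yl}-4,4,5,5-tetramethyl-1,3,2-dioxaborolane; 13 heptanal
Product: 15 (7S,9Z)-17-[3,5-bis(triisopropylsilyloxy)phenyl]heptadec-9-en-7-ol, via borate ester 14 (not isolated)
Conditions: 13 (2 equiv), toluene, 0 °C to rt, 48 h, no Lewis acid; N(CH2CH2OH)3, CH2Cl2, rt; chromatography on AgNO3-impregnated SiO2
Reagents that add atoms: none
Why: The aldehyde oxygen binds the boron of 12 and the C10 terminus adds to the carbonyl carbon through a closed six-membered chair (B, O, C11, C10, C9, C8), so that the C10–C11 bond forms on the allyl face from which the C8–B bond departs while the double bond moves from C9=C10 to C8=C9, which is the known closed-transition-state allylboration of aldehydes by enantioenriched α-substituted allylboronic esters with 1,3-chirality transfer. No ring is closed, the chair being only the transition-state array. The new C11 stereocentre is controlled by the (R)-C8–B centre: with the hexyl group of heptanal equatorial and the C1–C7 chain on C8 axial, the aldehyde face that gives (S)-C11 is attacked, and C8 is flattened to sp2 as one end of the Z alkene. The step needs Z over E selectivity, which rests on the axial preference of the C8 chain because an equatorial chain runs into the pinacolate oxygen and methyl groups on boron; with the pinacol ester this preference is expected to be only moderate, and since the competing chair with the chain equatorial would give the E alkene with (R)-C11, that product is a geometric isomer to be removed on the silver-loaded silica, so the enantiopurity of the Z product should follow that of 12. Heptanal is unbranched and reactive enough to need no Lewis acid, which is kept out because acid catalysis could alter the geometric preference, and the silyl ethers and arene are inert. Triethanolamine then releases the alcohol from borate ester 14.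

Step 8
Reactants: 15 (7S,9Z)-17-[3,5-bis(triisopropylsilyloxy)phenyl]heptadec-9-en-7-ol
Product: 16 5-[(8Z,11S)-11-hydroxyheptadec-8-en-1-yl]benzene-1,3-diol
Conditions: Bu4NF (2.5 equiv), AcOH (2.5 equiv), THF, 0 °C to rt
Reagents that add atoms: none
Why: Fluoride-induced desilylation cleaves both aryl silyl ethers through Si–F bond formation, acetic acid buffering the liberated phenoxides, and the secondary alcohol and Z alkene are untouched.

**Compound list**
1 | 3,5-dihydroxybenzaldehyde | O=Cc1cc(O)cc(O)c1 | starting material
2 | 3,5-bis(triisopropylsilyloxy)benzaldehyde | O=Cc1cc(O[Si](C(C)C)(C(C)C)C(C)C)cc(O[Si](C(C)C)(C(C)C)C(C)C)c1 | intermediate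
3 | 7-bromoheptan-1-ol | OCCCCCCCBr | starting material
4 | (7-hydroxyheptyl)triphenylphosphonium bromide | OCCCCCCC[P+](c1ccccc1)(c1ccccc1)c1ccccc1.[Br-] | intermediate
5 | lithium 7-(triphenylphosphoranylidene)heptan-1-olate (alkoxide ylide, not isolated) | [Li+].[O-]CCCCCCC=P(c1ccccc1)(c1ccccc1)c1ccccc1 | intermediate
6 | 8-[3,5-bis(triisopropylsilyloxy)phenyl]oct-7-en-1-ol (Z drawn; E/Z mixture acceptable) | OCCCCCC/C=C\c1cc(O[Si](C(C)C)(C(C)C)C(C)C)cc(O[Si](C(C)C)(C(C)C)C(C)C)c1 | intermediate
7 | 8-[3,5-bis(triisopropylsilyloxy)phenyl]octan-1-ol | OCCCCCCCCc1cc(O[Si](C(C)C)(C(C)C)C(C)C)cc(O[Si](C(C)C)(C(C)C)C(C)C)c1 | intermediate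
8 | 8-[3,5-bis(triisopropylsilyloxy)phenyl]octyl N,N-diisopropylcarbamate | CC(C)N(C(C)C)C(=O)OCCCCCCCCc1cc(O[Si](C(C)C)(C(C)C)C(C)C)cc(O[Si](C(C)C)(C(C)C)C(C)C)c1 | intermediate
9 | vinylboronic acid pinacol ester | C=CB1OC(C)(C)C(C)(C)O1 | starting material
10 | (S)-1-lithio-8-[3,5-bis(triisopropylsilyloxy)phenyl]octyl N,N-diisopropylcarbamate, (−)-sparteine complex (not isolated) | [Li][C@H](OC(=O)N(C(C)C)C(C)C)CCCCCCCc1cc(O[Si](C(C)C)(C(C)C)C(C)C)cc(O[Si](C(C)C)(C(C)C)C(C)C)c1 | intermediate
11 | lithium vinyl(pinacolato)borate complex of the (S)-α-carbamoyloxyalkyl group (not isolated) | [Li+].C=C[B-]1(OC(C)(C)C(C)(C)O1)[C@H](OC(=O)N(C(C)C)C(C)C)CCCCCCCc1cc(O[Si](C(C)C)(C(C)C)C(C)C)cc(O[Si](C(C)C)(C(C)C)C(C)C)c1 | intermediate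
12 | (R)-2-{10-[3,5-bis(triisopropylsilyloxy)phenyl]dec-1-en-3-yl}-4,4,5,5-tetramethyl-1,3,2-dioxaborolane | C=C[C@H](B1OC(C)(C)C(C)(C)O1)CCCCCCCc1cc(O[Si](C(C)C)(C(C)C)C(C)C)cc(O[Si](C(C)C)(C(C)C)C(C)C)c1 | intermediate
13 | heptanal | CCCCCCC=O | starting material
14 | 2-{[(7S,9Z)-17-[3,5-bis(triisopropylsilyloxy)phenyl]heptadec-9-en-7-yl]oxy}-4,4,5,5-tetramethyl-1,3,2-dioxaborolane (not isolated) | CCCCCC[C@H](OB1OC(C)(C)C(C)(C)O1)C/C=C\CCCCCCCc1cc(O[Si](C(C)C)(C(C)C)C(C)C)cc(O[Si](C(C)C)(C(C)C)C(C)C)c1 | intermediate
15 | (7S,9Z)-17-[3,5-bis(triisopropylsilyloxy)phenyl]heptadec-9-en-7-ol | CCCCCC[C@H](O)C/C=C\CCCCCCCc1cc(O[Si](C(C)C)(C(C)C)C(C)C)cc(O[Si](C(C)C)(C(C)C)C(C)C)c1 | intermediate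
16 | 5-[(8Z,11S)-11-hydroxyheptadec-8-en-1-yl]benzene-1,3-diol | CCCCCC[C@H](O)C/C=C\CCCCCCCc1cc(O)cc(O)c1 | target

**Step count**
Total steps: 8. Longest linear sequence: 7 steps (from 1 through steps 1, 3, 4, 5, 6, 7, 8; equally from 3 through steps 2 to 8).

**Steps most likely to fail**

Step 7. The chair with the C8 chain equatorial may compete more than hoped, eroding Z/E selectivity and costing material at the argentation separation. A first remedy within the same chemistry is a vinylboronic ester of a bulkier 1,2-diol in step 6. The fallback leaves boron chemistry and sets out from 7. Oxidation of 7 (Dess–Martin periodinane, NaHCO3, CH2Cl2) would give 8-[3,5-bis(triisopropylsilyloxy)phenyl]octanal F1. One-carbon homologation with lithiated trimethylsilyldiazomethane (Colvin rearrangement, THF, −78 °C to rt) would give 9-[3,5-bis(triisopropylsilyloxy)phenyl]non-1-yne F2. Its lithium acetylide (nBuLi, THF, −78 °C) with BF3·OEt2 would open commercial (S)-1,2-epoxyoctane at the terminal carbon to give (S)-17-[3,5-bis(triisopropylsilyloxy)phenyl]heptadec-9-yn-7-ol F3, C11 then coming from the epoxide. Semi-hydrogenation over Lindlar catalyst (Pd/CaCO3 poisoned with Pb(OAc)2, quinoline, H2, EtOAc) would give the Z alkene and rejoin the route at 15.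

Step 6. Deprotonation may be incomplete or poorly selective (loss of ee), the base may metalate the arene between the two silyloxy groups or the benzylic position, or the 1,2-shift may stall at the boronate complex. The fallback reaches 12 by catalytic asymmetric borylation and sets out from 7 through the aldehyde F1 described above. Still–Gennari olefination (methyl bis(2,2,2-trifluoroethyl)phosphonoacetate, KN(SiMe3)2, 18-crown-6, THF, −78 °C) would give methyl (Z)-10-[3,5-bis(triisopropylsilyloxy)phenyl]dec-2-enoate F4. Reduction with iBu2AlH (CH2Cl2, −78 °C) would give (Z)-10-[3,5-bis(triisopropylsilyloxy)phenyl]dec-2-en-1-ol F5. Methyl chloroformate and pyridine would give (Z)-10-[3,5-bis(triisopropylsilyloxy)phenyl]dec-2-en-1-yl methyl carbonate F6. Copper-catalysed enantioselective γ-selective (SN2') borylation with B2pin2 (CuOtBu, monovalent copper, with the QuinoxP* antipode that delivers the (R) product, THF) would then give the α-chiral allylboronate and rejoin the route at 12.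

Step 3. The lithium alkoxide carried by the ylide may attack an aryl silyl ether (silyl transfer), or the doubly deprotonated salt may react sluggishly. The fallback sets out from 2. Methylenation with Ph3P=CH2 (methyltriphenylphosphonium bromide, KOtBu, THF) would give 3,5-bis(triisopropylsilyloxy)styrene F7. Cross-metathesis with commercial oct-7-en-1-ol using second-generation Grubbs catalyst (CH2Cl2, 40 °C) would give the aryl octenol, mainly as the E isomer, which is immaterial, and rejoin the route at 6.

Further compounds
F1 | step 7 | 8-[3,5-bis(triisopropylsilyloxy)phenyl]octanal | O=CCCCCCCCc1cc(O[Si](C(C)C)(C(C)C)C(C)C)cc(O[Si](C(C)C)(C(C)C)C(C)C)c1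
F2 | step 7 | 9-[3,5-bis(triisopropylsilyloxy)phenyl]non-1-yne | C#CCCCCCCCc1cc(O[Si](C(C)C)(C(C)C)C(C)C)cc(O[Si](C(C)C)(C(C)C)C(C)C)c1
F3 | step 7 | (S)-17-[3,5-bis(triisopropylsilyloxy)phenyl]heptadec-9-yn-7-ol | CCCCCC[C@H](O)CC#CCCCCCCCc1cc(O[Si](C(C)C)(C(C)C)C(C)C)cc(O[Si](C(C)C)(C(C)C)C(C)C)c1
F4 | step 6 | methyl (Z)-10-[3,5-bis(triisopropylsilyloxy)phenyl]dec-2-enoate | COC(=O)/C=C\CCCCCCCc1cc(O[Si](C(C)C)(C(C)C)C(C)C)cc(O[Si](C(C)C)(C(C)C)C(C)C)c1
F5 | step 6 | (Z)-10-[3,5-bis(triisopropylsilyloxy)phenyl]dec-2-en-1-ol | OC/C=C\CCCCCCCc1cc(O[Si](C(C)C)(C(C)C)C(C)C)cc(O[Si](C(C)C)(C(C)C)C(C)C)c1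
F6 | step 6 | (Z)-10-[3,5-bis(triisopropylsilyloxy)phenyl]dec-2-en-1-yl methyl carbonate | COC(=O)OC/C=C\CCCCCCCc1cc(O[Si](C(C)C)(C(C)C)C(C)C)cc(O[Si](C(C)C)(C(C)C)C(C)C)c1
F7 | step 3 | 3,5-bis(triisopropylsilyloxy)styrene | C=Cc1cc(O[Si](C(C)C)(C(C)C)C(C)C)cc(O[Si](C(C)C)(C(C)C)C(C)C)c1
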